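Abbreviations: TBDPS = tert-butyldiphenylsilyl, PT = 1-phenyl-1H-tetrazol-5-yl, MOP = 2-methoxypropan-2-yl.
Assumption: the carbinol centre made in step 5 and the ketal centre of 16/17 are carried as epimer mixtures, because both are destroyed before the target's stereocentres are fixed.

**Retrosynthetic overview**
1. Acid ⇐ methyl ester ⇐ (E,E,E)-triene by Julia–Kocienski coupling of a C9 alkyl PT-sulfone on the dioxolane with (2E,4E)-hepta-2,4-dienal, done after all Lewis-acidic peroxide steps.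
2. Key C–C bond (C3–CH2CO2Me): Mukaiyama aldol-type addition of the silyl ketene acetal of methyl acetate to the peroxycarbenium ion from a 3-methoxy-1,2-dioxolane; the C3 epimers are separated.
3. 3-Methoxy-1,2-dioxolane ⇐ β-hydroperoxy methyl ketone ⇐ H2O2 opening (inversion) of an enantioenriched 2,2,4-trisubstituted oxetane; this sets C5.
4. Oxetane ⇐ 2,4-diol ⇐ epoxy alcohol (Sharpless epoxidation, oxidation, MeMgBr, directed hydride opening) ⇐ (E)-allylic alcohol ⇐ carboalumination of TBDPS-protected undec-10-yn-1-ol.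
5. Ring order: oxirane (step 3, opened in step 6) → oxetane (step 8, opened in step 9) → 1,2-dioxolane (step 12), the only ring of the target.

**Route**

Step 1
Reactants: 1 undec-10-yn-1-ol
Product: 2 tert-butyl(diphenyl)(undec-10-yn-1-yloxy)silane
Conditions: TBDPSCl, imidazole, DMF, 0 °C → rt
Reagents that add atoms: tert-butyl(chloro)diphenylsilane, CC(C)(C)[Si](Cl)(c1ccccc1)c1ccccc1
Why: Silylation of the primary alcohol gives an acid- and base-robust ether that masks the future sulfone terminus through the organometallic and Lewis-acidic steps.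

Step 2
Reactants: 2 tert-butyl(diphenyl)(undec-10-yn-1-yloxy)silane
Product: 5 (2E)-12-(TBDPSO)-3-methyldodec-2-en-1-ol, via alkenyldimethylalane 3 (not isolated), via lithium alkenylalanate 4 (not isolated)
Conditions: Me3Al, Cp2ZrCl2 (25 mol %), CH2Cl2, 0 °C → rt; then n-BuLi, THF, −78 °C; (CH2O)n, → rt; 1 M HCl
Reagents that add atoms: trimethylaluminium, C[Al](C)C; paraformaldehyde (reacting as formaldehyde), C=O
Why: Negishi zirconium-catalysed carboalumination adds Me–Al syn across the terminal alkyne, and hydroxymethylation of the derived alanate proceeds with retention, so only the (E)-trisubstituted allylic alcohol is formed.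

Step 3
Reactants: 5 (2E)-12-(TBDPSO)-3-methyldodec-2-en-1-ol
Product: 6 [(2R,3R)-3-[9-(TBDPSO)nonyl]-3-methyloxiran-2-yl]methanol
Conditions: Ti(OiPr)4 (10 mol %), D-(−)-diethyl tartrate (12 mol %), t-BuOOH, 4 Å MS, CH2Cl2, −20 °C
Reagents that add atoms: tert-butyl hydroperoxide, CC(C)(C)OO
Why: Sharpless asymmetric epoxidation with the D-(−)-tartrate gives the (2R,3R)-epoxide from this geraniol-type (E)-allylic alcohol (≥90% ee expected), which fixes the configuration of the future C5 carbon–oxygen centre.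

Step 4
Reactants: 6 [(2R,3R)-3-[9-(TBDPSO)nonyl]-3-methyloxiran-2-yl]methanol
Product: 7 (2S,3R)-3-[9-(TBDPSO)nonyl]-3-methyloxirane-2-carbaldehyde
Conditions: TEMPO (10 mol %), PhI(OAc)2, CH2Cl2, rt
Reagents that add atoms: none
Why: Oxoammonium (TEMPO/PhI(OAc)2) oxidation stops at the aldehyde under near-neutral conditions that spare the epoxide and silyl ether; the C2 descriptor changes only through CIP priorities.

Step 5
Reactants: 7 (2S,3R)-3-[9-(TBDPSO)nonyl]-3-methyloxirane-2-carbaldehyde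
Product: 8 (1RS)-1-[(2R,3R)-3-[9-(TBDPSO)nonyl]-3-methyloxiran-2-yl]ethan-1-ol
Conditions: MeMgBr, THF, −78 °C; then aq. NH4Cl
Reagents that add atoms: methylmagnesium bromide, C[Mg]Br
Why: Grignard 1,2-addition to the epoxy aldehyde is far faster than epoxide opening at −78 °C; the new carbinol centre forms as an epimer mixture, which does not matter because it is oxidised in step 11.

Step 6
Reactants: 8 (1RS)-1-[(2R,3R)-3-[9-(TBDPSO)nonyl]-3-methyloxiran-2-yl]ethan-1-ol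
Product: 9 (2RS,4R)-13-(TBDPSO)-4-methyltridecane-2,4-diol
Conditions: NaAlH2(OCH2CH2OMe)2, THF, 0 °C → rt
Reagents that add atoms: none
Why: Hydroxyl-directed reductive opening of the 2,3-epoxy alcohol delivers hydride to the carbinol-proximal, less substituted epoxide carbon, giving the 1,3-diol with the tertiary C–O bond and its (R) configuration untouched.

Step 7
Reactants: 9 (2RS,4R)-13-(TBDPSO)-4-methyltridecane-2,4-diol
Product: 10 (2RS,4R)-13-(TBDPSO)-4-hydroxy-4-methyltridecan-2-yl methanesulfonate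
Conditions: MsCl (1.1 equiv), Et3N, CH2Cl2, −40 → 0 °C
Reagents that add atoms: methanesulfonyl chloride, CS(=O)(=O)Cl
Why: Sulfonylation is selective for the secondary over the hindered tertiary hydroxyl, activating the carbon that the tertiary alkoxide will displace.

Step 8
Reactants: 10 (2RS,4R)-13-(TBDPSO)-4-hydroxy-4-methyltridecan-2-yl methanesulfonate
Product: 11 (2R,4RS)-2-[9-(TBDPSO)nonyl]-2,4-dimethyloxetane
Conditions: KOtBu, THF, 0 °C → rt
Reagents that add atoms: none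
Why: Intramolecular Williamson etherification (4-exo-tet) of the tertiary alkoxide on the secondary mesylate closes the oxetane with retention at the quaternary carbon, whose C–O bond is not involved.

Step 9
Reactants: 11 (2R,4RS)-2-[9-(TBDPSO)nonyl]-2,4-dimethyloxetane
Product: 12 (2RS,4S)-13-(TBDPSO)-4-hydroperoxy-4-methyltridecan-2-ol
Conditions: H2O2 (anhydrous in Et2O, excess), TMSOTf (20 mol %), Et2O, −78 → 0 °C
Reagents that add atoms: hydrogen peroxide, OO
Why: Lewis-acid-activated oxetane opening by H2O2 occurs at the tertiary C–O bond through a tight ion pair with inversion, turning the (R) ether carbon into the (S)-tertiary hydroperoxide that becomes C5 of the target.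

Step 10
Reactants: 12 (2RS,4S)-13-(TBDPSO)-4-hydroperoxy-4-methyltridecan-2-ol
Product: 13 (2RS,4S)-13-(TBDPSO)-4-(MOP-peroxy)-4-methyltridecan-2-ol
Conditions: 2-methoxypropene (1.2 equiv), PPTS (cat.), CH2Cl2, −20 → 0 °C
Reagents that add atoms: 2-methoxypropene, COC(C)=C
Why: Acid-catalysed peroxyketalisation; the more acidic, alpha-effect-nucleophilic OOH adds to the enol ether faster than the secondary alcohol, so the hydroperoxide is masked for the oxidation.

Step 11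
Reactants: 13 (2RS,4S)-13-(TBDPSO)-4-(MOP-peroxy)-4-methyltridecan-2-ol
Product: 14 (4S)-13-(TBDPSO)-4-(MOP-peroxy)-4-methyltridecan-2-one
Conditions: Dess–Martin periodinane, pyridine, CH2Cl2, 0 °C → rt
Reagents that add atoms: none
Why: Dess–Martin oxidation converts both carbinol epimers into the single methyl ketone under buffered conditions that tolerate the peroxyketal and leave the quaternary peroxide carbon alone.

Step 12
Reactants: 14 (4S)-13-(TBDPSO)-4-(MOP-peroxy)-4-methyltridecan-2-one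
Product: 17 (3RS,5S)-5-[9-(TBDPSO)nonyl]-3-methoxy-3,5-dimethyl-1,2-dioxolane, via hydroperoxy ketone 15 (not isolated), via 3-hydroxy-1,2-dioxolane 16 (not isolated)
Conditions: p-TsOH·H2O (5 mol %), MeOH, 0 °C → rt
Reagents that add atoms: methanol, CO
Why: Acid methanolysis removes the peroxyketal, the freed β-hydroperoxy ketone closes to the cyclic peroxyhemiketal, and Fischer-type ketal exchange gives the 3-methoxy-1,2-dioxolane; C5 is untouched and the C3 anomer mixture is inconsequential.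

Step 13
Reactants: 17 (3RS,5S)-5-[9-(TBDPSO)nonyl]-3-methoxy-3,5-dimethyl-1,2-dioxolane; 18 tert-butyl[(1-methoxyethenyl)oxy]dimethylsilane
Product: 20 methyl 2-[(3R,5S)-5-[9-(TBDPSO)nonyl]-3,5-dimethyl-1,2-dioxolan-3-yl]acetate, via peroxycarbenium ion 19 (not isolated)
Conditions: TiCl4 (1.1 equiv), CH2Cl2, −78 °C; then H2O; SiO2 chromatography (HPLC if needed)
Reagents that add atoms: none
Why: Mukaiyama aldol-type addition: TiCl4 ionises the peroxyketal to a peroxycarbenium ion that the silyl ketene acetal traps at carbon without O–O cleavage; C3 forms with almost no facial bias (about 1:1), so the (3R,5S) isomer (acetate arm trans to the long chain) is separated chromatographically from its C3 epimer.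

Step 14
Reactants: 20 methyl 2-[(3R,5S)-5-[9-(TBDPSO)nonyl]-3,5-dimethyl-1,2-dioxolan-3-yl]acetate
Product: 21 methyl 2-[(3R,5S)-5-(9-hydroxynonyl)-3,5-dimethyl-1,2-dioxolan-3-yl]acetate
Conditions: HF·pyridine, pyridine, THF, 0 °C → rt
Reagents that add atoms: none
Why: Fluoride-driven desilylation under mildly acidic conditions frees the primary alcohol without the basic conditions that could open the β-peroxy ester.

Step 15
Reactants: 21 methyl 2-[(3R,5S)-5-(9-hydroxynonyl)-3,5-dimethyl-1,2-dioxolan-3-yl]acetate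
Product: 22 methyl 2-[(3R,5S)-5-[9-(methanesulfonyloxy)nonyl]-3,5-dimethyl-1,2-dioxolan-3-yl]acetate
Conditions: MsCl, Et3N, CH2Cl2, 0 °C
Reagents that add atoms: methanesulfonyl chloride, CS(=O)(=O)Cl
Why: Mesylation activates the primary alcohol without a phosphine, which could reduce the peroxide.

Step 16
Reactants: 22 methyl 2-[(3R,5S)-5-[9-(methanesulfonyloxy)nonyl]-3,5-dimethyl-1,2-dioxolan-3-yl]acetate
Product: 23 methyl 2-[(3R,5S)-3,5-dimethyl-5-[9-(PT-sulfanyl)nonyl]-1,2-dioxolan-3-yl]acetate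
Conditions: sodium 1-phenyl-1H-tetrazole-5-thiolate, DMF, rt
Reagents that add atoms: sodium 1-phenyl-1H-tetrazole-5-thiolate, [Na+].[S-]c1nnnn1-c1ccccc1
Why: SN2 displacement of the primary mesylate by the soft, weakly basic thiolate occurs at sulfur and leaves the hindered tetrasubstituted peroxide and the ester alone.

Step 17
Reactants: 23 methyl 2-[(3R,5S)-3,5-dimethyl-5-[9-(PT-sulfanyl)nonyl]-1,2-dioxolan-3-yl]acetate
Product: 24 methyl 2-[(3R,5S)-3,5-dimethyl-5-[9-(PT-sulfonyl)nonyl]-1,2-dioxolan-3-yl]acetate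
Conditions: (NH4)6Mo7O24·4H2O (10 mol %), 30% aq. H2O2, EtOH, 0 °C → rt
Reagents that add atoms: hydrogen peroxide, OO
Why: Molybdate-catalysed sulfide-to-sulfone oxidation is electrophilic at sulfur and does not affect the dialkyl peroxide or the ester.

Step 18
Reactants: 24 methyl 2-[(3R,5S)-3,5-dimethyl-5-[9-(PT-sulfonyl)nonyl]-1,2-dioxolan-3-yl]acetate; 25 (2E,4E)-hepta-2,4-dienal
Product: 27 methyl 2-[(3R,5S)-5-[(9E,11E,13E)-hexadeca-9,11,13-trien-1-yl]-3,5-dimethyl-1,2-dioxolan-3-yl]acetate, via potassium sulfonyl carbanion 26 (not isolated)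
Conditions: KN(SiMe3)2 (1.05 equiv), THF, −78 °C, 30 min; then 25, −78 °C → rt
Reagents that add atoms: none
Why: Julia–Kocienski olefination: the premetalated PT-sulfone adds to the dienal, and Smiles rearrangement with loss of SO2 and PT-olate gives the new C9=C10 bond E-selectively, while the less acidic ester α-protons are left alone at −78 °C and the 2E,4E bonds of 25 carry over unchanged.

Step 19
Reactants: 27 methyl 2-[(3R,5S)-5-[(9E,11E,13E)-hexadeca-9,11,13-trien-1-yl]-3,5-dimethyl-1,2-dioxolan-3-yl]acetate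
Product: 29 2-[(3R,5S)-5-[(9E,11E,13E)-hexadeca-9,11,13-trien-1-yl]-3,5-dimethyl-1,2-dioxolan-3-yl]acetic acid, via lithium carboxylate 28 (not isolated)
Conditions: LiOH·H2O, THF/H2O (3:1), 0 °C → rt; then 1 M HCl to pH 3, 0 °C
Reagents that add atoms: lithium hydroxide, [Li+].[OH-]
Why: Saponification at low temperature cleaves the methyl ester; the peroxide carbons carry no α-hydrogen (no Kornblum–DeLaMare cleavage) and neither stereocentre nor the triene is touched.

**Compound list**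
1 | undec-10-yn-1-ol | C#CCCCCCCCCCO | starting material
2 | tert-butyl(diphenyl)(undec-10-yn-1-yloxy)silane | C#CCCCCCCCCCO[Si](c1ccccc1)(c1ccccc1)C(C)(C)C | intermediate
3 | [(1E)-11-(TBDPSO)-2-methylundec-1-en-1-yl]dimethylalumane | C[Al](C)/C=C(\C)CCCCCCCCCO[Si](c1ccccc1)(c1ccccc1)C(C)(C)C | intermediate
4 | lithium butyl[(1E)-11-(TBDPSO)-2-methylundec-1-en-1-yl]dimethylaluminate | [Li+].CCCC[Al-](C)(C)/C=C(\C)CCCCCCCCCO[Si](c1ccccc1)(c1ccccc1)C(C)(C)C | intermediate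
5 | (2E)-12-(TBDPSO)-3-methyldodec-2-en-1-ol | OC/C=C(\C)CCCCCCCCCO[Si](c1ccccc1)(c1ccccc1)C(C)(C)C | intermediate
6 | [(2R,3R)-3-[9-(TBDPSO)nonyl]-3-methyloxiran-2-yl]methanol | OC[C@H]1O[C@]1(C)CCCCCCCCCO[Si](c2ccccc2)(c2ccccc2)C(C)(C)C | intermediate
7 | (2S,3R)-3-[9-(TBDPSO)nonyl]-3-methyloxirane-2-carbaldehyde | O=C[C@H]1O[C@]1(C)CCCCCCCCCO[Si](c2ccccc2)(c2ccccc2)C(C)(C)C | intermediate
8 | (1RS)-1-[(2R,3R)-3-[9-(TBDPSO)nonyl]-3-methyloxiran-2-yl]ethan-1-ol (carbinol epimers) | CC(O)[C@H]1O[C@]1(C)CCCCCCCCCO[Si](c2ccccc2)(c2ccccc2)C(C)(C)C | intermediate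
9 | (2RS,4R)-13-(TBDPSO)-4-methyltridecane-2,4-diol | CC(O)C[C@](C)(O)CCCCCCCCCO[Si](c1ccccc1)(c1ccccc1)C(C)(C)C | intermediate
10 | (2RS,4R)-13-(TBDPSO)-4-hydroxy-4-methyltridecan-2-yl methanesulfonate | CC(OS(C)(=O)=O)C[C@](C)(O)CCCCCCCCCO[Si](c1ccccc1)(c1ccccc1)C(C)(C)C | intermediate
11 | (2R,4RS)-2-[9-(TBDPSO)nonyl]-2,4-dimethyloxetane | CC1C[C@@](C)(CCCCCCCCCO[Si](c2ccccc2)(c2ccccc2)C(C)(C)C)O1 | intermediate
12 | (2RS,4S)-13-(TBDPSO)-4-hydroperoxy-4-methyltridecan-2-ol | CC(O)C[C@@](C)(OO)CCCCCCCCCO[Si](c1ccccc1)(c1ccccc1)C(C)(C)C | intermediate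
13 | (2RS,4S)-13-(TBDPSO)-4-[(2-methoxypropan-2-yl)peroxy]-4-methyltridecan-2-ol | CC(O)C[C@@](C)(OOC(C)(C)OC)CCCCCCCCCO[Si](c1ccccc1)(c1ccccc1)C(C)(C)C | intermediate
14 | (4S)-13-(TBDPSO)-4-[(2-methoxypropan-2-yl)peroxy]-4-methyltridecan-2-one | CC(=O)C[C@@](C)(OOC(C)(C)OC)CCCCCCCCCO[Si](c1ccccc1)(c1ccccc1)C(C)(C)C | intermediate
15 | (4S)-13-(TBDPSO)-4-hydroperoxy-4-methyltridecan-2-one | CC(=O)C[C@@](C)(OO)CCCCCCCCCO[Si](c1ccccc1)(c1ccccc1)C(C)(C)C | intermediate
16 | (3RS,5S)-5-[9-(TBDPSO)nonyl]-3,5-dimethyl-1,2-dioxolan-3-ol | CC1(O)C[C@](C)(CCCCCCCCCO[Si](c2ccccc2)(c2ccccc2)C(C)(C)C)OO1 | intermediate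
17 | (3RS,5S)-5-[9-(TBDPSO)nonyl]-3-methoxy-3,5-dimethyl-1,2-dioxolane | COC1(C)C[C@](C)(CCCCCCCCCO[Si](c2ccccc2)(c2ccccc2)C(C)(C)C)OO1 | intermediate
18 | tert-butyl[(1-methoxyethenyl)oxy]dimethylsilane | COC(=C)O[Si](C)(C)C(C)(C)C | starting material
19 | (5S)-5-[9-(TBDPSO)nonyl]-3,5-dimethyl-4,5-dihydro-1,2-dioxol-2-ium (peroxycarbenium ion) | C[C@]1(CCCCCCCCCO[Si](c2ccccc2)(c2ccccc2)C(C)(C)C)CC(C)=[O+]O1 | intermediate
20 | methyl 2-[(3R,5S)-5-[9-(TBDPSO)nonyl]-3,5-dimethyl-1,2-dioxolan-3-yl]acetate | CC(C)(C)[Si](c1ccccc1)(c1ccccc1)OCCCCCCCCC[C@@]1(C)C[C@](C)(CC(=O)OC)OO1 | intermediate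
21 | methyl 2-[(3R,5S)-5-(9-hydroxynonyl)-3,5-dimethyl-1,2-dioxolan-3-yl]acetate | OCCCCCCCCC[C@@]1(C)C[C@](C)(CC(=O)OC)OO1 | intermediate
22 | methyl 2-[(3R,5S)-5-[9-(methanesulfonyloxy)nonyl]-3,5-dimethyl-1,2-dioxolan-3-yl]acetate | CS(=O)(=O)OCCCCCCCCC[C@@]1(C)C[C@](C)(CC(=O)OC)OO1 | intermediate
23 | methyl 2-[(3R,5S)-3,5-dimethyl-5-{9-[(1-phenyl-1H-tetrazol-5-yl)sulfanyl]nonyl}-1,2-dioxolan-3-yl]acetate | c1ccccc1-n1nnnc1SCCCCCCCCC[C@@]1(C)C[C@](C)(CC(=O)OC)OO1 | intermediate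
24 | methyl 2-[(3R,5S)-3,5-dimethyl-5-{9-[(1-phenyl-1H-tetrazol-5-yl)sulfonyl]nonyl}-1,2-dioxolan-3-yl]acetate | c1ccccc1-n1nnnc1S(=O)(=O)CCCCCCCCC[C@@]1(C)C[C@](C)(CC(=O)OC)OO1 | intermediate
25 | (2E,4E)-hepta-2,4-dienal | CC/C=C/C=C/C=O | starting material
26 | potassium α-sulfonyl carbanion of 24 | [K+].c1ccccc1-n1nnnc1S(=O)(=O)[CH-]CCCCCCCC[C@@]1(C)C[C@](C)(CC(=O)OC)OO1 | intermediate
27 | methyl 2-[(3R,5S)-5-[(9E,11E,13E)-hexadeca-9,11,13-trien-1-yl]-3,5-dimethyl-1,2-dioxolan-3-yl]acetate | CC/C=C/C=C/C=C/CCCCCCCC[C@@]1(C)C[C@](C)(CC(=O)OC)OO1 | intermediate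
28 | lithium 2-[(3R,5S)-5-[(9E,11E,13E)-hexadeca-9,11,13-trien-1-yl]-3,5-dimethyl-1,2-dioxolan-3-yl]acetate | [Li+].CC/C=C/C=C/C=C/CCCCCCCC[C@@]1(C)C[C@](C)(CC(=O)[O-])OO1 | intermediate
29 | 2-[(3R,5S)-5-[(9E,11E,13E)-hexadeca-9,11,13-trien-1-yl]-3,5-dimethyl-1,2-dioxolan-3-yl]acetic acid | CC/C=C/C=C/C=C/CCCCCCCC[C@@]1(C)C[C@](C)(CC(=O)O)OO1 | target

**Totals and risks**
Total step count: 19. Longest linear sequence: 19 steps (1 → 29); 18 and 25 are bought.

The three steps most likely to fail: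

Step 9 (oxetane perhydrolysis). Risks are competing ionisation or elimination at the secondary oxetane carbon, partial loss of stereospecificity at the tertiary centre, and silyl ether loss under the acid. The fallback postpones the methyl ketone so that the ring to be opened is a 2,2-disubstituted oxetane in which only the tertiary C–O bond can ionise. It sets out from 6: NaAlH2(OCH2CH2OMe)2 opening gives (3R)-12-(TBDPSO)-3-methyldodecane-1,3-diol F1. Selective primary tosylation (TsCl, pyridine) gives (3R)-12-(TBDPSO)-3-hydroxy-3-methyldodecyl 4-methylbenzenesulfonate F2, and KOtBu closes (2R)-2-[9-(TBDPSO)nonyl]-2-methyloxetane F3. H2O2/TMSOTf then gives, with inversion, (3S)-12-(TBDPSO)-3-hydroperoxy-3-methyldodecan-1-ol F4. 2-Methoxypropene/PPTS gives (3S)-12-(TBDPSO)-3-(MOP-peroxy)-3-methyldodecan-1-ol F5, and Dess–Martin oxidation gives (3S)-12-(TBDPSO)-3-(MOP-peroxy)-3-methyldodecanal F6. MeMgBr at −78 °C, where carbonyl addition outruns attack on the peroxyketal, comes back to the route at 13.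

Step 13 (peroxycarbenium aldol). Risks are the roughly 1:1 C3 selectivity, a difficult epimer separation, and decomposition of the peroxide by TiCl4. The fallback replaces the ketene acetal by an allyl nucleophile and unmasks the acetate afterwards. It sets out from 17: allyltrimethylsilane with SnCl4 in CH2Cl2 at −78 °C (Hosomi–Sakurai allylation of the same peroxycarbenium ion) gives, after separation of the C3 epimers, (3S,5S)-5-[9-(TBDPSO)nonyl]-3,5-dimethyl-3-(prop-2-en-1-yl)-1,2-dioxolane F7; the descriptor is 3S only because of CIP priorities. Ozonolysis (O3, CH2Cl2/MeOH, −78 °C; Me2S) gives 2-[(3R,5S)-5-[9-(TBDPSO)nonyl]-3,5-dimethyl-1,2-dioxolan-3-yl]acetaldehyde F8. Pinnick oxidation (NaClO2, NaH2PO4, 2-methyl-2-butene) gives 2-[(3R,5S)-5-[9-(TBDPSO)nonyl]-3,5-dimethyl-1,2-dioxolan-3-yl]acetic acid F9, and Me3SiCHN2 in MeOH/toluene comes back to the route at 20.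

Step 18 (Julia–Kocienski olefination). Risks are base-induced retro-oxa-Michael opening of the β-peroxy ester and incomplete E selectivity; a minor 9Z isomer would be removed on AgNO3-impregnated silica. The fallback runs the olefination on the carboxylate, whose α-protons KN(SiMe3)2 does not remove at −78 °C, so the ring-opening pathway is shut off. It sets out from 23: LiOH in THF/H2O gives 2-[(3R,5S)-3,5-dimethyl-5-[9-(PT-sulfanyl)nonyl]-1,2-dioxolan-3-yl]acetic acid F10. (NH4)6Mo7O24·4H2O/H2O2 oxidation gives 2-[(3R,5S)-3,5-dimethyl-5-[9-(PT-sulfonyl)nonyl]-1,2-dioxolan-3-yl]acetic acid F11. KN(SiMe3)2 (2.1 equiv) in THF at −78 °C, then 25 and acidic work-up, comes back to the route at 29.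

Further compounds
F1 | step 9 | (3R)-12-(TBDPSO)-3-methyldodecane-1,3-diol | OCC[C@](C)(O)CCCCCCCCCO[Si](c1ccccc1)(c1ccccc1)C(C)(C)C
F2 | step 9 | (3R)-12-(TBDPSO)-3-hydroxy-3-methyldodecyl 4-methylbenzenesulfonate | Cc1ccc(cc1)S(=O)(=O)OCC[C@](C)(O)CCCCCCCCCO[Si](c1ccccc1)(c1ccccc1)C(C)(C)C
F3 | step 9 | (2R)-2-[9-(TBDPSO)nonyl]-2-methyloxetane | C[C@@]1(CCCCCCCCCO[Si](c2ccccc2)(c2ccccc2)C(C)(C)C)CCO1
F4 | step 9 | (3S)-12-(TBDPSO)-3-hydroperoxy-3-methyldodecan-1-ol | OCC[C@@](C)(OO)CCCCCCCCCO[Si](c1ccccc1)(c1ccccc1)C(C)(C)C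
F5 | step 9 | (3S)-12-(TBDPSO)-3-[(2-methoxypropan-2-yl)peroxy]-3-methyldodecan-1-ol | OCC[C@@](C)(OOC(C)(C)OC)CCCCCCCCCO[Si](c1ccccc1)(c1ccccc1)C(C)(C)C
F6 | step 9 | (3S)-12-(TBDPSO)-3-[(2-methoxypropan-2-yl)peroxy]-3-methyldodecanal | O=CC[C@@](C)(OOC(C)(C)OC)CCCCCCCCCO[Si](c1ccccc1)(c1ccccc1)C(C)(C)C
F7 | step 13 | (3S,5S)-5-[9-(TBDPSO)nonyl]-3,5-dimethyl-3-(prop-2-en-1-yl)-1,2-dioxolane | CC(C)(C)[Si](c1ccccc1)(c1ccccc1)OCCCCCCCCC[C@@]1(C)C[C@](C)(CC=C)OO1
F8 | step 13 | 2-[(3R,5S)-5-[9-(TBDPSO)nonyl]-3,5-dimethyl-1,2-dioxolan-3-yl]acetaldehyde | CC(C)(C)[Si](c1ccccc1)(c1ccccc1)OCCCCCCCCC[C@@]1(C)C[C@](C)(CC=O)OO1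
F9 | step 13 | 2-[(3R,5S)-5-[9-(TBDPSO)nonyl]-3,5-dimethyl-1,2-dioxolan-3-yl]acetic acid | CC(C)(C)[Si](c1ccccc1)(c1ccccc1)OCCCCCCCCC[C@@]1(C)C[C@](C)(CC(=O)O)OO1
F10 | step 18 | 2-[(3R,5S)-3,5-dimethyl-5-{9-[(1-phenyl-1H-tetrazol-5-yl)sulfanyl]nonyl}-1,2-dioxolan-3-yl]acetic acid | c1ccccc1-n1nnnc1SCCCCCCCCC[C@@]1(C)C[C@](C)(CC(=O)O)OO1
F11 | step 18 | 2-[(3R,5S)-3,5-dimethyl-5-{9-[(1-phenyl-1H-tetrazol-5-yl)sulfonyl]nonyl}-1,2-dioxolan-3-yl]acetic acid | c1ccccc1-n1nnnc1S(=O)(=O)CCCCCCCCC[C@@]1(C)C[C@](C)(CC(=O)O)OO1
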